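The route rests on opening the ten-membered carbocycle at C6–C7 while re-forming C4–C9 (germacrane numbering), which reduces the germacranolide to a carvone-derived cyclohexenol bearing two alkenyl groups. The C9 oxygen, C8, C7, oxygenated C6 and the C4=C5 alkene of the target are the δ,ε-unsaturated carbonyl array left by an oxy-Cope shift, and C9–C10(Me)=C1–C2–C3–C4 is the six-membered ring of carvone. One anionic [3,3] shift thus expands the cyclohexene by four atoms into the (1Z,4E)-cyclodecadienone and sets C6 and C7 together. Its precursor is a trans-1,2-dialkenylcyclohexenol with an (E)-silyl enol ether on quaternary C4 and a Roche-ester-derived (E)-alkenyl chain on the C9 carbinol; the γ-lactone is closed afterwards.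

Key step: step 13

Remark 1: atom labels C1–C15 are the germacrane positions of the target and are used for every intermediate (carvone C1, C2, C3, C4, C5, C6 become C9, C10, C1, C2, C3, C4).
Remark 2: in step 3 the two acetyl carbons of the new C3 acetate are taken to be the former isopropenyl carbon and its methyl group, with the carbonyl oxygen coming from acetate.
Remark 3: compound 4 is carried on as its epimer mixture at the allyl-bearing carbon, since that centre is enolized again in step 2.

Step 1
Reactants: 1 (R)-carvone; 2 allyl bromide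
Product: 4 (5R,6S)-6-allylcarvone (trans epimer major), via lithium dienolate of carvone 3 (not isolated)
Conditions: LiN(iPr)2 (1.1 equiv), THF, −78 °C; then 2, −78 → 0 °C
Reagents that add atoms: allyl bromide (2), C=CCBr
Why: Enolate alkylation: LiN(iPr)2 removes the α′ proton kinetically to give the cross-conjugated dienolate, and SN2 attack on allyl bromide brings in the future C5–C6 unit mainly anti to the isopropenyl group, the epimer ratio being irrelevant because this centre is planarized again in step 2.

Step 2
Reactants: 4 6-allylcarvone; 5 iodomethane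
Product: 7 (5S,6R)-6-allyl-6-methylcarvone (allyl cis to isopropenyl), via lithium dienolate of 6-allylcarvone 6 (not isolated)
Conditions: LiN(iPr)2 (1.2 equiv), THF, −78 °C; then MeI, DMPU, −78 → 0 °C
Reagents that add atoms: iodomethane (5), CI
Why: Second enolate alkylation: the tetrasubstituted enolate is methylated on the face opposite the adjacent isopropenyl group, which creates the quaternary carbon (future C4, R) with allyl cis and methyl trans to isopropenyl.

Step 3
Reactants: 7 6-allyl-6-methylcarvone
Product: 9 methyl 2-[(1R,6R)-6-acetoxy-1,3-dimethyl-2-oxocyclohex-3-en-1-yl]acetate, via bis(methoxy hydroperoxide) 8 (not isolated)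
Conditions: O3, CH2Cl2/MeOH, Sudan Red 7B indicator, −78 °C; then Ac2O, Et3N, DMAP (cat.), 0 °C → rt
Reagents that add atoms: ozone, [O-][O+]=O; methanol, CO; acetic anhydride, CC(=O)OC(C)=O
Why: Ozonolysis in methanol followed by acylation: ozone cleaves the two terminal alkenes ahead of the deactivated ring alkene (indicator end point), methanol traps both carbonyl oxides, and Ac2O/Et3N then sets off a Criegee rearrangement of the tertiary peroxide (the ring carbon migrates to oxygen with retention, giving the C3 acetate) and a dehydrative fragmentation of the secondary one to the methyl ester, while any allyl-derived material left at the aldehyde level by the alternative ozonide cleavage converges with 9 in step 4.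

Step 4
Reactants: 9 acetate methyl ester enone
Product: 10 (5R,6R)-6-(2-hydroxyethyl)-2,6-dimethylcyclohex-2-ene-1,5-diol (C9 carbinol epimers)
Conditions: iBu2AlH (7 equiv), CH2Cl2, −78 → 0 °C; KNaC4H4O6 (aq)
Reagents that add atoms: none
Why: Exhaustive hydride reduction: iBu2AlH adds 1,2 to the enone and cleaves the acetate and the methyl ester, so one triol results whatever the C9 carbinol configuration, which is erased in step 5.

Step 5
Reactants: 10 triol
Product: 11 (5R,6R)-5-hydroxy-6-(2-hydroxyethyl)-2,6-dimethylcyclohex-2-en-1-one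
Conditions: MnO2 (excess), CH2Cl2, rt
Reagents that add atoms: none
Why: Chemoselective allylic oxidation: MnO2 reoxidizes only the allylic C9 alcohol to the enone and leaves the saturated C3 and C6 hydroxyls alone.

Step 6
Reactants: 11 enone diol
Product: 13 (5R,6R)-5-(tert-butyldimethylsilyloxy)-2,6-dimethyl-6-[2-(triethylsilyloxy)ethyl]cyclohex-2-en-1-one, via primary triethylsilyl ether 12 (not isolated)
Conditions: TESOTf (1.05 equiv), 2,6-lutidine, CH2Cl2, −78 °C; then TBSOTf (1.5 equiv), −78 → 0 °C
Reagents that add atoms: triethylsilyl trifluoromethanesulfonate, CC[Si](CC)(CC)OS(=O)(=O)C(F)(F)F; tert-butyldimethylsilyl trifluoromethanesulfonate, CC(C)(C)[Si](C)(C)OS(=O)(=O)C(F)(F)F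
Why: Silyl ether formation with silyl triflates and a hindered pyridine base: at −78 °C the triethylsilyl group goes to the unhindered primary C6 hydroxyl, the more forcing TBSOTf then caps the neopentylic C3 hydroxyl, and the nearly neutral medium spares the β-hydroxy ketone from retro-aldol cleavage.

Step 7
Reactants: 13 bis(silyl ether)
Product: 14 2-[(1R,6R)-6-(tert-butyldimethylsilyloxy)-1,3-dimethyl-2-oxocyclohex-3-en-1-yl]acetaldehyde
Conditions: (COCl)2, DMSO, CH2Cl2, −78 → −30 °C; then Et3N, −78 → 0 °C
Reagents that add atoms: none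
Why: Swern oxidation used as an oxidative desilylation: the activated sulfoxide cleaves the primary triethylsilyl ether and oxidizes it to the aldehyde in the same flask, whereas the hindered secondary TBS ether does not react.

Step 8
Reactants: 14 keto aldehyde
Product: 15 (5R,6R)-5-(tert-butyldimethylsilyloxy)-2,6-dimethyl-6-[(E)-2-(triisopropylsilyloxy)ethenyl]cyclohex-2-en-1-one
Conditions: TIPSOTf (1.2 equiv), Et3N, CH2Cl2, −78 °C → rt; chromatography on Et3N-deactivated silica
Reagents that add atoms: triisopropylsilyl trifluoromethanesulfonate, CC(C)[Si](OS(=O)(=O)C(F)(F)F)(C(C)C)C(C)C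
Why: Silyl enol ether formation by soft enolization (silyl triflate plus amine): the aldehyde is O-silylated and deprotonated at C5, the quaternary C4 beside the new C5=C6 bond disfavours the Z isomer and the transition state leading to it (tert-alkyl group cis to OSi), so the E isomer is expected, and the enone has no α-hydrogen that could compete.

Step 9
Reactants: 16 methyl (S)-3-hydroxy-2-methylpropanoate
Product: 17 methyl (S)-3-(tert-butyldimethylsilyloxy)-2-methylpropanoate
Conditions: TBSCl, imidazole, CH2Cl2, 0 °C → rt
Reagents that add atoms: tert-butyldimethylsilyl chloride, CC(C)(C)[Si](C)(C)Cl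
Why: Routine silylation of the primary alcohol under mild base, which does not touch the α-stereocentre of the ester.

Step 10
Reactants: 17 silylated ester
Product: 18 (S)-3-(tert-butyldimethylsilyloxy)-2-methylpropanal
Conditions: iBu2AlH (1.1 equiv), CH2Cl2, −78 °C; MeOH, then KNaC4H4O6 (aq)
Reagents that add atoms: none
Why: Partial ester reduction: at −78 °C the aluminium hemiacetal formed by one hydride transfer persists until work-up and then releases the aldehyde, which is used crude because its α-centre epimerizes easily.

Step 11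
Reactants: 18 aldehyde; 19 iodoform
Product: 20 (R,E)-tert-butyl[(4-iodo-2-methylbut-3-en-1-yl)oxy]dimethylsilane
Conditions: CrCl2 (6 equiv), CHI3 (2 equiv), THF, 0 °C
Reagents that add atoms: iodoform (19), IC(I)I
Why: Takai olefination: the geminal dichromium reagent generated from iodoform and CrCl2 (divalent chromium) adds to the aldehyde and eliminates to the E alkenyl iodide under non-basic conditions that preserve the α-stereocentre.

Step 12
Reactants: 15 enone with the E silyl enol ether; 20 alkenyl iodide
Product: 22 (1S,5R,6R)-1-[(1E,3R)-4-(tert-butyldimethylsilyloxy)-3-methylbut-1-en-1-yl]-5-(tert-butyldimethylsilyloxy)-2,6-dimethyl-6-[(E)-2-(triisopropylsilyloxy)ethenyl]cyclohex-2-en-1-ol (alkenyl groups trans), via alkenyllithium 21 (not isolated)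
Conditions: 20 (1.5 equiv), t-BuLi (3.0 equiv), Et2O, −78 °C; then 15, Et2O, −78 °C; H2O
Reagents that add atoms: none
Why: Iodine–lithium exchange with retention of alkene geometry followed by 1,2-addition to the enone: the C3 silyloxy group and the C4 alkenyl group shield the same face of the ring, so the alkenyllithium enters from the opposite face, which makes the two alkenyl groups trans and the new C9 carbinol S.

Step 13
Reactants: 22 trans-dialkenylcyclohexenol
Product: 25 (3R,6S,7S,11R)-3,12-bis(tert-butyldimethylsilyloxy)-6-(triisopropylsilyloxy)germacra-1(10)Z,4E-dien-9-one, via potassium alkoxide 23 (not isolated), via potassium enolate 24 (not isolated)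
Conditions: KH (1.5 equiv), 18-crown-6 (1.5 equiv), THF, 0 °C → rt; then AcOH, THF, −78 °C
Reagents that add atoms: none
Why: KH with 18-crown-6 gives the free potassium alkoxide 23, which undergoes a concerted anionic oxy-Cope [3,3] shift through a chair in which C7=C8–C9 and C4–C5=C6 overlap, C4–C9 breaking as C6–C7 forms, and the cross-conjugated enolate 24 is then protonated at C8 to the enone. The closest known reaction type is the alkoxide-accelerated ring expansion of trans-1,2-divinylcyclohexanols to cyclodec-5-enones, applied here to a substrate that has a silyl enol ether as one terminus. The ten-membered ring is not closed end to end but arises by four-atom ring expansion of the cyclohexene, so no macrocyclization entropy is paid and the ring alkene is carried over as Z C1=C10, while the equatorial C3–C4 bond becomes the E C4=C5 alkene. C6 and C7 (both S) are created together under control of the chair: the two E termini hold OTIPS and the C11 chain equatorial, which puts H6 and H7 anti as the trans lactone needs, and the R configuration of C4 decides which faces pair. The step needs one chair only and pure E geometry at both alkenes, which the trans arrangement of the alkenyl groups (a single chair reaches overlap) and the stereodefined steps 8 and 11 secure. Kinetic C-protonation of 24 with acetic acid at −78 °C keeps the enone Z and leaves the allylic silyl ethers in place.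

Step 14
Reactants: 25 tris(silyl ether) dienone
Product: 26 (3R,6S,7S,11R)-3,6,12-trihydroxygermacra-1(10)Z,4E-dien-9-one
Conditions: Bu4NF (6 equiv), AcOH (6 equiv), THF, 0 → 40 °C
Reagents that add atoms: none
Why: Fluoride-mediated desilylation: all three silyl ethers are cleaved while acetic acid keeps the medium close to neutral, which protects the Z enone from vinylogous retro-aldol cleavage and C11 from epimerization, and a reversible C6–O–C9 hemiketal form of the triol is of no consequence.

Step 15
Reactants: 26 triol
Product: 28 (3R,6S,7S,11R)-3-hydroxy-9-oxogermacra-1(10)Z,4E-dien-12,6-olide, via lactol 27 (not isolated)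
Conditions: TEMPO (20 mol %), PhI(OAc)2 (2.5 equiv), CH2Cl2, rt
Reagents that add atoms: none
Why: TEMPO-mediated oxidative lactonization: the oxoammonium species oxidizes the primary C12 alcohol selectively, the C6 hydroxyl traps the aldehyde as a five-membered lactol and this is oxidized on to the lactone, whose trans fusion follows from the anti H6/H7 relationship set in step 13.

Step 16
Reactants: 28 hydroxy lactone
Product: 29 (6S,7S,11R)-3,9-dioxogermacra-1(10)Z,4E-dien-12,6-olide
Conditions: Dess–Martin periodinane (1.3 equiv), NaHCO3, CH2Cl2, 0 °C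
Reagents that add atoms: none
Why: Dess–Martin oxidation under bicarbonate buffering turns the allylic C3 alcohol into the enone without acid or base, which matters because C2 of the product lies between a ketone and a vinylogous ketone and enolizes readily.

Step 17
Reactants: 29 dione lactone
Product: 30 (3S,6S,7S,9S,11R)-3,9-dihydroxygermacra-1(10)Z,4E-dien-12,6-olide
Conditions: (R)-1-methyl-3,3-diphenyltetrahydro-1H,3H-pyrrolo[1,2-c][1,3,2]oxazaborole (40 mol %), catecholborane (4 equiv), toluene/CH2Cl2, −78 °C; MeOH
Reagents that add atoms: none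
Why: Corey–Bakshi–Shibata reduction under reagent control: at each ketone the methyl-bearing alkene carbon (C4 or C10) is the large flank and the ring CH2 (C2 or C8) the small one, so the (R)-oxazaborolidine should deliver hydride to give the S carbinol at both C3 and C9, and catecholborane at −78 °C reduces neither the lactone nor the conjugated alkenes.

Step 18
Reactants: 30 diol lactone
Product: 31 (3S,6S,7S,9S,11R)-3,9-diacetoxygermacra-1(10)Z,4E-dien-12,6-olide
Conditions: Ac2O, Et3N, DMAP (cat.), CH2Cl2, 0 °C → rt
Reagents that add atoms: acetic anhydride, CC(=O)OC(C)=O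
Why: DMAP-catalysed acylation of the two secondary allylic alcohols under conditions too mild to epimerize C11 or open the lactone.

Compound list
1 | (R)-carvone | CC1=CC[C@@H](C(C)=C)CC1=O | starting material
2 | allyl bromide | C=CCBr | starting material
3 | lithium dienolate of (R)-carvone | CC1=CC[C@@H](C(C)=C)C=C1O[Li] | intermediate
4 | (5R,6S)-6-allylcarvone (trans epimer drawn) | CC1=CC[C@@H](C(C)=C)[C@H](CC=C)C1=O | intermediate
5 | iodomethane | CI | starting material
6 | lithium dienolate of 6-allylcarvone | CC1=CC[C@@H](C(C)=C)C(CC=C)=C1O[Li] | intermediate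
7 | (5S,6R)-6-allyl-6-methylcarvone, allyl cis to isopropenyl | CC1=CC[C@@H](C(C)=C)[C@@](C)(CC=C)C1=O | intermediate
8 | bis(α-methoxy hydroperoxide) from ozonolysis of 7 in methanol | CC1=CC[C@@H](C(C)(OC)OO)[C@@](C)(CC(OC)OO)C1=O | intermediate
9 | methyl 2-[(1R,6R)-6-acetoxy-1,3-dimethyl-2-oxocyclohex-3-en-1-yl]acetate | CC1=CC[C@@H](OC(C)=O)[C@@](C)(CC(=O)OC)C1=O | intermediate
10 | (5R,6R)-6-(2-hydroxyethyl)-2,6-dimethylcyclohex-2-ene-1,5-diol, C9 carbinol epimers | CC1=CC[C@@H](O)[C@@](C)(CCO)C1O | intermediate
11 | (5R,6R)-5-hydroxy-6-(2-hydroxyethyl)-2,6-dimethylcyclohex-2-en-1-one | CC1=CC[C@@H](O)[C@@](C)(CCO)C1=O | intermediate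
12 | primary triethylsilyl ether of 11 | CC1=CC[C@@H](O)[C@@](C)(CCO[Si](CC)(CC)CC)C1=O | intermediate
13 | (5R,6R)-5-(tert-butyldimethylsilyloxy)-2,6-dimethyl-6-[2-(triethylsilyloxy)ethyl]cyclohex-2-en-1-one | CC1=CC[C@@H](O[Si](C)(C)C(C)(C)C)[C@@](C)(CCO[Si](CC)(CC)CC)C1=O | intermediate
14 | 2-[(1R,6R)-6-(tert-butyldimethylsilyloxy)-1,3-dimethyl-2-oxocyclohex-3-en-1-yl]acetaldehyde | CC1=CC[C@@H](O[Si](C)(C)C(C)(C)C)[C@@](C)(CC=O)C1=O | intermediate
15 | (5R,6R)-5-(tert-butyldimethylsilyloxy)-2,6-dimethyl-6-[(E)-2-(triisopropylsilyloxy)ethenyl]cyclohex-2-en-1-one | CC1=CC[C@@H](O[Si](C)(C)C(C)(C)C)[C@@](C)(/C=C/O[Si](C(C)C)(C(C)C)C(C)C)C1=O | intermediate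
16 | methyl (S)-3-hydroxy-2-methylpropanoate (Roche ester) | C[C@@H](CO)C(=O)OC | starting material
17 | methyl (S)-3-(tert-butyldimethylsilyloxy)-2-methylpropanoate | C[C@@H](CO[Si](C)(C)C(C)(C)C)C(=O)OC | intermediate
18 | (S)-3-(tert-butyldimethylsilyloxy)-2-methylpropanal | C[C@@H](CO[Si](C)(C)C(C)(C)C)C=O | intermediate
19 | iodoform | IC(I)I | starting material
20 | (R,E)-tert-butyl[(4-iodo-2-methylbut-3-en-1-yl)oxy]dimethylsilane | C[C@@H](CO[Si](C)(C)C(C)(C)C)/C=C/I | intermediate
21 | (R,E)-[4-(tert-butyldimethylsilyloxy)-3-methylbut-1-en-1-yl]lithium | C[C@@H](CO[Si](C)(C)C(C)(C)C)/C=C/[Li] | intermediate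
22 | (1S,5R,6R)-1-[(1E,3R)-4-(tert-butyldimethylsilyloxy)-3-methylbut-1-en-1-yl]-5-(tert-butyldimethylsilyloxy)-2,6-dimethyl-6-[(E)-2-(triisopropylsilyloxy)ethenyl]cyclohex-2-en-1-ol | CC1=CC[C@@H](O[Si](C)(C)C(C)(C)C)[C@@](C)(/C=C/O[Si](C(C)C)(C(C)C)C(C)C)[C@]1(O)/C=C/[C@@H](C)CO[Si](C)(C)C(C)(C)C | intermediate
23 | potassium alkoxide of 22 | CC1=CC[C@@H](O[Si](C)(C)C(C)(C)C)[C@@](C)(/C=C/O[Si](C(C)C)(C(C)C)C(C)C)[C@]1(O[K])/C=C/[C@@H](C)CO[Si](C)(C)C(C)(C)C | intermediate
24 | potassium C8=C9 enolate of the ten-membered ring | [K]O/C1=C\[C@@H]([C@@H](C)CO[Si](C)(C)C(C)(C)C)[C@@H](/C=C(\C)[C@H](O[Si](C)(C)C(C)(C)C)C/C=C\1C)O[Si](C(C)C)(C(C)C)C(C)C | intermediate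
25 | (3R,6S,7S,11R)-3,12-bis(tert-butyldimethylsilyloxy)-6-(triisopropylsilyloxy)germacra-1(10)Z,4E-dien-9-one | O=C1C[C@@H]([C@@H](C)CO[Si](C)(C)C(C)(C)C)[C@@H](/C=C(\C)[C@H](O[Si](C)(C)C(C)(C)C)C/C=C\1C)O[Si](C(C)C)(C(C)C)C(C)C | intermediate
26 | (3R,6S,7S,11R)-3,6,12-trihydroxygermacra-1(10)Z,4E-dien-9-one | O=C1C[C@@H]([C@@H](C)CO)[C@@H](/C=C(\C)[C@H](O)C/C=C\1C)O | intermediate
27 | lactol between C12 and the C6 oxygen, C3 hydroxyl free | O=C1C[C@@H]2[C@@H](/C=C(\C)[C@H](O)C/C=C\1C)OC(O)[C@@H]2C | intermediate
28 | (3R,6S,7S,11R)-3-hydroxy-9-oxogermacra-1(10)Z,4E-dien-12,6-olide | O=C1C[C@@H]2[C@@H](/C=C(\C)[C@H](O)C/C=C\1C)OC(=O)[C@@H]2C | intermediate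
29 | (6S,7S,11R)-3,9-dioxogermacra-1(10)Z,4E-dien-12,6-olide | O=C1C[C@@H]2[C@@H](/C=C(\C)C(=O)C/C=C\1C)OC(=O)[C@@H]2C | intermediate
30 | (3S,6S,7S,9S,11R)-3,9-dihydroxygermacra-1(10)Z,4E-dien-12,6-olide | O[C@H]1C[C@@H]2[C@@H](/C=C(\C)[C@@H](O)C/C=C\1C)OC(=O)[C@@H]2C | intermediate
31 | (3S,6S,7S,9S,11R)-3,9-diacetoxygermacra-1(10)Z,4E-dien-12,6-olide | CC(=O)O[C@H]1C[C@@H]2[C@@H](/C=C(\C)[C@@H](OC(C)=O)C/C=C\1C)OC(=O)[C@@H]2C | target

Total step count: 18. Longest linear sequence: 15 steps from (R)-carvone (steps 1–8 and 12–18); steps 9–11 are the three-step branch to the alkenyl iodide.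

Steps most likely to fail

Step 13, the ring expansion. Instead of rearranging, the naked alkoxide may pass the syn-axial C3 silyl group to the C9 oxygen (O-to-O silyl migration), or the C4–C9 bond may break heterolytically without recombination. The fallback leaves the anionic manifold for the neutral siloxy-Cope variant and sets out from carbinol 22. Silylation with N-(trimethylsilyl)imidazole gives the trimethylsilyl ether F1. Heating F1 in o-dichlorobenzene at about 200 °C in base-washed glassware should drive the same chair [3,3] shift to the ten-membered trimethylsilyl enol ether F2. Brief K2CO3/MeOH at 0 °C cleaves only the enol silyl group, and the route is rejoined at ketone 25.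

Step 17, the double reduction. The conformation of the ten-membered ring may override the catalyst at one carbonyl and give poor facial selectivity, and the dione may enolize at C2 before it is reduced. The fallback never forms the dione and sets C3 by inversion; it sets out from ketone 25. Reduction at C9 alone with the same oxazaborolidine and catecholborane gives the 9S alcohol F3, which is acetylated (Ac2O, DMAP) to the acetate F4. Bu4NF/AcOH then gives the triol acetate F5, and TEMPO/PhI(OAc)2 closes the lactone to the 3R hydroxy lactone F6. A Mitsunobu reaction with acetic acid (PPh3, diisopropyl azodicarboxylate, THF, 0 °C) inverts C3 while installing the second acetate, and the sequence arrives directly at target 31.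

Step 8, the enol ether geometry. Geometric control in the enolization may be incomplete, and the chair of step 13 would carry any Z enol ether into the C6 epimer. The fallback separates bond formation from geometry control; it sets out from aldehyde 14, which is silylated as in step 8 without regard to selectivity. The resulting mixture, containing the Z enol ether F7, is equilibrated in a separate operation with catalytic RuHCl(CO)(PPh3)3 (a divalent ruthenium hydride) in toluene at 80 °C. Reversible hydrometalation and β-hydride elimination across C5=C6 can only interconvert the two geometries because C4 is quaternary. The strain of a cis tert-alkyl/silyloxy pair should drive the mixture to the E enol ether 15, where the route is rejoined.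

Further compounds
F1 | step 13 | trimethylsilyl ether of carbinol 22 | CC1=CC[C@@H](O[Si](C)(C)C(C)(C)C)[C@@](C)(/C=C/O[Si](C(C)C)(C(C)C)C(C)C)[C@]1(O[Si](C)(C)C)/C=C/[C@@H](C)CO[Si](C)(C)C(C)(C)C
F2 | step 13 | ten-membered C8=C9 trimethylsilyl enol ether corresponding to ketone 25 | C[Si](C)(C)O/C1=C\[C@@H]([C@@H](C)CO[Si](C)(C)C(C)(C)C)[C@@H](/C=C(\C)[C@H](O[Si](C)(C)C(C)(C)C)C/C=C\1C)O[Si](C(C)C)(C(C)C)C(C)C
F3 | step 17 | (3R,6S,7S,9S,11R)-3,12-bis(tert-butyldimethylsilyloxy)-6-(triisopropylsilyloxy)germacra-1(10)Z,4E-dien-9-ol | O[C@H]1C[C@@H]([C@@H](C)CO[Si](C)(C)C(C)(C)C)[C@@H](/C=C(\C)[C@H](O[Si](C)(C)C(C)(C)C)C/C=C\1C)O[Si](C(C)C)(C(C)C)C(C)C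
F4 | step 17 | 9-acetate of F3 | CC(=O)O[C@H]1C[C@@H]([C@@H](C)CO[Si](C)(C)C(C)(C)C)[C@@H](/C=C(\C)[C@H](O[Si](C)(C)C(C)(C)C)C/C=C\1C)O[Si](C(C)C)(C(C)C)C(C)C
F5 | step 17 | (3R,6S,7S,9S,11R)-9-acetoxygermacra-1(10)Z,4E-diene-3,6,12-triol | CC(=O)O[C@H]1C[C@@H]([C@@H](C)CO)[C@@H](/C=C(\C)[C@H](O)C/C=C\1C)O
F6 | step 17 | (3R,6S,7S,9S,11R)-9-acetoxy-3-hydroxygermacra-1(10)Z,4E-dien-12,6-olide | CC(=O)O[C@H]1C[C@@H]2[C@@H](/C=C(\C)[C@H](O)C/C=C\1C)OC(=O)[C@@H]2C
F7 | step 8 | (Z)-enol ether isomer of 15 | CC1=CC[C@@H](O[Si](C)(C)C(C)(C)C)[C@@](C)(/C=C\O[Si](C(C)C)(C(C)C)C(C)C)C1=O
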